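## Retrosynthetic overview

1. Feature: C2 of the 2,3-dihydrobenzofuran (ring B: O1–C2–C3–C3a–C7a) is a CH bonded to O1, to C3 and to C1' of the trimethoxyphenyl ring. It can therefore be supplied as the carbon of dichloromethyllithium, placed between a C3–boron bond and an aryl Grignard reagent, with boron holding the place of O1.
2. Disconnections: O1–C2 (Mitsunobu closure with inversion) back to a C2 alcohol and a C2 boronic ester; C2–C3 and C2–C1' by two 1,2-shifts on boron (step 7); C3–CH3 and C3–C3a by a first homologation of the aryl boronic ester (step 5).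
3. Stereocontrol: one director on boron, (S,S)-1,2-dicyclohexylethane-1,2-diol, sets C3 and then C2. It gives (R)-α-chloro boronic esters and each Grignard displacement inverts. C–B oxidation retains and ring closure inverts C2, which leads to (2R,3R).
4. Rings: benzene ring A (from 5-bromovanillin, E-propenyl group installed in step 2) and the trimethoxyphenyl ring are bought. The only ring made is dihydrofuran ring B, closed last (step 10).

Key step: step 7

Remarks before the steps:
- Atom labels follow benzofuran numbering of the target (O1, C2, C3, C3a, C4 to C7, C7a; C1' is the ipso carbon of the trimethoxyphenyl ring). Ar = 3-methoxy-5-[(E)-prop-1-enyl]-2-(prop-2-enyloxy)phenyl.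
- Spectator groups: the phenol is carried as its allyl ether and C5 already carries the E-propenyl group, so no hydrogenolysis and no late olefination are needed. Both groups should be inert to organolithium, carbenoid and Grignard reagents at low temperature.
- Dichloromethyllithium 9 does not keep. Step 4 is a reagent preparation that is run afresh immediately before step 5 and again immediately before step 7, and the cold solution is used in the same flask.
- Assumption: 5-(ethylsulfonyl)-1-phenyl-1H-tetrazole and (1S,2S)-1,2-dicyclohexylethane-1,2-diol are taken as purchasable reagents.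
- The C3 carbon keeps one geometry from 13 to 22. Its descriptor reads R in 13, 17, 20, 21 and 22 and S in 19 only because the ranking of its neighbours changes.

## Route

Step 1
Reactants: 1 5-bromovanillin
Product: 2 3-bromo-5-methoxy-4-(prop-2-enyloxy)benzaldehyde
Conditions: allyl bromide, K2CO3, DMF, rt
Reagents that add atoms: allyl bromide, C=CCBr
Why: Williamson ether synthesis: the phenol, acidified by the para-formyl and ortho-bromo groups, is alkylated cleanly on oxygen, and the allyl ether is chosen because it withstands organolithium, carbenoid and Grignard reagents and is later removed by zerovalent palladium without touching an alkene.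

Step 2
Reactants: 2 3-bromo-5-methoxy-4-(prop-2-enyloxy)benzaldehyde
Product: 3 1-bromo-3-methoxy-5-[(E)-prop-1-enyl]-2-(prop-2-enyloxy)benzene
Conditions: 5-(ethylsulfonyl)-1-phenyl-1H-tetrazole, KN(SiMe3)2, DME, −60 °C → rt
Reagents that add atoms: 5-(ethylsulfonyl)-1-phenyl-1H-tetrazole, CCS(=O)(=O)c1nnnn1-c1ccccc1
Why: Julia–Kocienski olefination: the metalated ethyl sulfone adds to the aryl aldehyde, Smiles rearrangement and loss of SO2 and tetrazololate follow, and aryl aldehydes with 1-phenyltetrazolyl sulfones should give mainly the E alkene, so that the propenyl geometry is fixed early and any Z isomer can be removed (AgNO3-impregnated silica or crystallisation) before the boron chemistry.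

Step 3
Reactants: 3 1-bromo-3-methoxy-5-[(E)-prop-1-enyl]-2-(prop-2-enyloxy)benzene; 4 (1S,2S)-1,2-dicyclohexylethane-1,2-diol
Product: 7 aryl boronic ester of diol 4 [(4S,5S)-2-Ar-4,5-dicyclohexyl-1,3,2-dioxaborolane], via aryllithium 5 (not isolated), via triisopropoxyborate 6 (not isolated)
Conditions: n-BuLi, THF, −78 °C; B(OiPr)3, −78 °C → rt; then 4, AcOH, rt
Reagents that add atoms: triisopropyl borate, CC(C)OB(OC(C)C)OC(C)C
Why: Bromine–lithium exchange at −78 °C outruns any attack on the allyl ether or the alkene, the aryllithium is trapped by the borate ester, and on neutralisation with acetic acid the chelating diol displaces isopropanol to give the robust five-membered boronic ester (borylation then transesterification).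

Step 4
Reactants: 8 dichloromethane
Product: 9 dichloromethyllithium (THF solution at −100 °C, used at once)
Conditions: n-BuLi, THF, −100 °C
Reagents that add atoms: n-butyllithium, [Li]CCCC
Why: Deprotonation of dichloromethane by n-butyllithium (formation of a halogen-stabilised lithium carbenoid) is fast at −100 °C, a temperature at which the carbenoid does not yet lose LiCl, so the cold solution can take up a boronic ester in the same flask.

Step 5
Reactants: 7 aryl boronic ester of diol 4; 9 dichloromethyllithium
Product: 13 (1R)-1-arylethyl boronic ester [(4S,5S)-4,5-dicyclohexyl-2-[(1R)-1-Ar-ethyl]-1,3,2-dioxaborolane], via dichloromethyl borate 10 (not isolated), via chlorobenzyl boronic ester 11 (not isolated), via methyl borate 12 (not isolated)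
Conditions: 9 (THF, −100 °C), then 7; ZnCl2, −100 °C → rt; then MeMgBr, −78 °C → rt
Reagents that add atoms: methylmagnesium bromide, C[Mg]Br
Why: Matteson homologation: 9 adds to boron, ZnCl2 promotes the 1,2-shift of the aryl group with loss of the chloride chosen by the (S,S)-diol to give the (R)-chloride 11, and MeMgBr then adds to boron and methyl shifts to carbon with inversion, which sets C3 as (R) in 13; 11 is not isolated because benzylic α-chloro boronic esters epimerise on standing with chloride.

Step 6
Reactants: 14 5-bromo-1,2,3-trimethoxybenzene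
Product: 15 (3,4,5-trimethoxyphenyl)magnesium bromide
Conditions: Mg, I2 (cat.), THF, rt → 50 °C
Reagents that add atoms: magnesium, [Mg]
Why: Grignard formation by insertion of magnesium into the aryl–bromine bond of an electron-rich aryl bromide in THF, the solution being titrated and used directly.

Step 7
Reactants: 13 (1R)-1-arylethyl boronic ester; 9 dichloromethyllithium; 15 (3,4,5-trimethoxyphenyl)magnesium bromide
Product: 19 (1S,2S)-2-aryl-1-(3,4,5-trimethoxyphenyl)propyl boronic ester [(4S,5S)-4,5-dicyclohexyl-2-[(1S,2S)-2-Ar-1-(3,4,5-trimethoxyphenyl)propyl]-1,3,2-dioxaborolane], via dichloromethyl borate 16 (not isolated), via chloro boronic ester 17 (not isolated), via aryl borate 18 (not isolated)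
Conditions: 9 (THF, −100 °C, freshly made by step 4), then 13; ZnCl2, −100 °C → rt; then 15 (excess), −78 °C → rt
Reagents that add atoms: none
Why: Carbenoid 9 adds to boron of 13 to give borate 16, ZnCl2 then assists loss of one chloride while the secondary benzylic C3 group shifts from boron to carbon with retention (C2–C3 bond, chloro boronic ester 17), and Grignard reagent 15 adds to boron (borate 18) so that the trimethoxyphenyl group shifts to C2 with inversion and expels the second chloride (C2–C1' bond). The closest known reaction type is the Matteson homologation of chiral diol boronic esters with dichloromethyllithium followed by Grignard displacement, which is used iteratively on secondary alkyl boronic esters and with aryl Grignard reagents. No ring closes in this step; ring B is closed only in step 10. The new C2 stereocentre is set by the C2-symmetric (S,S)-diol on boron, which in the zinc-bound borate decides which of the two diastereotopic chlorides leaves and so gives the (1R) chloride 17, and the stereospecific inversion by the aryl group converts it into the (1S) boronic ester, while C3 keeps its configuration because a migrating carbon does. The step needs reagent control that overrides the neighbouring C3 centre and a chloride 17 that does not epimerise, which the diol director (the same one that set C3) and the chloride-binding ZnCl2 at low temperature should secure, ZnCl2 also speeding the carbon shift. The allyl ether and the E-propenyl group should be inert to the carbenoid at −100 °C and to the Grignard reagent, provided that 9 is used in only slight excess.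

Step 8
Reactants: 19 (1S,2S)-2-aryl-1-(3,4,5-trimethoxyphenyl)propyl boronic ester
Product: 20 (1S,2R)-2-Ar-1-(3,4,5-trimethoxyphenyl)propan-1-ol
Conditions: H2O2 (30% aq.), NaOH, THF/H2O, 0 °C → rt
Reagents that add atoms: hydrogen peroxide, OO
Why: Oxidation of the carbon–boron bond by hydroperoxide anion goes by a 1,2-shift of C2 from boron to oxygen with retention, so the (1S) alcohol should result and the diol is released for recovery, while the aryl ethers and both alkenes are inert to alkaline H2O2.

Step 9
Reactants: 20 (1S,2R)-2-Ar-1-(3,4,5-trimethoxyphenyl)propan-1-ol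
Product: 21 2-[(1S,2R)-1-hydroxy-1-(3,4,5-trimethoxyphenyl)propan-2-yl]-6-methoxy-4-[(E)-prop-1-enyl]phenol
Conditions: Pd(PPh3)4 (cat.), morpholine, THF, rt
Reagents that add atoms: none
Why: Tsuji–Trost deallylation: zerovalent palladium ionises the aryl allyl ether to a π-allyl complex and phenoxide, morpholine takes up the allyl group, and neither the benzylic alcohol nor the conjugated E-propenyl group reacts.

Step 10
Reactants: 21 2-[(1S,2R)-1-hydroxy-1-(3,4,5-trimethoxyphenyl)propan-2-yl]-6-methoxy-4-[(E)-prop-1-enyl]phenol
Product: 22 (2R,3R)-7-methoxy-3-methyl-5-[(E)-prop-1-enyl]-2-(3,4,5-trimethoxyphenyl)-2,3-dihydro-1-benzofuran (target)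
Conditions: PPh3, DIAD, THF, 0 °C → rt
Reagents that add atoms: none
Why: Mitsunobu etherification: the phenol protonates the phosphine–azodicarboxylate betaine, the secondary benzylic alcohol becomes an oxyphosphonium leaving group and the phenoxide displaces it in a 5-exo-tet SN2 closure of ring B with inversion at C2, which gives the (2R) centre trans to the C3 methyl group; should some ionisation compete, the cation is also expected to close mainly to this trans ring.

## Compound list

1 | 5-bromovanillin (3-bromo-4-hydroxy-5-methoxybenzaldehyde) | O=Cc1cc(Br)c(O)c(OC)c1 | starting material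
2 | 3-bromo-5-methoxy-4-(prop-2-enyloxy)benzaldehyde | O=Cc1cc(Br)c(OCC=C)c(OC)c1 | intermediate
3 | 1-bromo-3-methoxy-5-[(E)-prop-1-enyl]-2-(prop-2-enyloxy)benzene | C/C=C/c1cc(Br)c(OCC=C)c(OC)c1 | intermediate
4 | (1S,2S)-1,2-dicyclohexylethane-1,2-diol | O[C@@H](C1CCCCC1)[C@@H](O)C1CCCCC1 | starting material
5 | {3-methoxy-5-[(E)-prop-1-enyl]-2-(prop-2-enyloxy)phenyl}lithium | C/C=C/c1cc([Li])c(OCC=C)c(OC)c1 | intermediate
6 | lithium {3-methoxy-5-[(E)-prop-1-enyl]-2-(prop-2-enyloxy)phenyl}tri(propan-2-yloxy)borate | [Li+].C/C=C/c1cc([B-](OC(C)C)(OC(C)C)OC(C)C)c(OCC=C)c(OC)c1 | intermediate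
7 | (4S,5S)-4,5-dicyclohexyl-2-{3-methoxy-5-[(E)-prop-1-enyl]-2-(prop-2-enyloxy)phenyl}-1,3,2-dioxaborolane | C/C=C/c1cc(B2O[C@@H](C3CCCCC3)[C@H](C3CCCCC3)O2)c(OCC=C)c(OC)c1 | intermediate
8 | dichloromethane | ClCCl | starting material
9 | dichloromethyllithium | [Li]C(Cl)Cl | intermediate
10 | lithium borate from 7 and 9 (boron carries Ar, CHCl2 and the diol) | [Li+].C/C=C/c1cc([B-]2(C(Cl)Cl)O[C@@H](C3CCCCC3)[C@H](C3CCCCC3)O2)c(OCC=C)c(OC)c1 | intermediate
11 | (4S,5S)-2-[(R)-chloro{3-methoxy-5-[(E)-prop-1-enyl]-2-(prop-2-enyloxy)phenyl}methyl]-4,5-dicyclohexyl-1,3,2-dioxaborolane | C/C=C/c1cc([C@H](Cl)B2O[C@@H](C3CCCCC3)[C@H](C3CCCCC3)O2)c(OCC=C)c(OC)c1 | intermediate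
12 | bromomagnesium borate from 11 and MeMgBr (boron carries the (R)-chloro(aryl)methyl group, CH3 and the diol) | [Mg+2].[Br-].C/C=C/c1cc([C@H](Cl)[B-]2(C)O[C@@H](C3CCCCC3)[C@H](C3CCCCC3)O2)c(OCC=C)c(OC)c1 | intermediate
13 | (4S,5S)-4,5-dicyclohexyl-2-[(1R)-1-{3-methoxy-5-[(E)-prop-1-enyl]-2-(prop-2-enyloxy)phenyl}ethyl]-1,3,2-dioxaborolane | C/C=C/c1cc([C@@H](C)B2O[C@@H](C3CCCCC3)[C@H](C3CCCCC3)O2)c(OCC=C)c(OC)c1 | intermediate
14 | 5-bromo-1,2,3-trimethoxybenzene | COc1cc(Br)cc(OC)c1OC | starting material
15 | (3,4,5-trimethoxyphenyl)magnesium bromide | COc1cc([Mg]Br)cc(OC)c1OC | intermediate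
16 | lithium borate from 13 and 9 (boron carries the (1R)-1-arylethyl group, CHCl2 and the diol) | [Li+].C/C=C/c1cc([C@@H](C)[B-]2(C(Cl)Cl)O[C@@H](C3CCCCC3)[C@H](C3CCCCC3)O2)c(OCC=C)c(OC)c1 | intermediate
17 | (4S,5S)-2-[(1R,2R)-1-chloro-2-{3-methoxy-5-[(E)-prop-1-enyl]-2-(prop-2-enyloxy)phenyl}propyl]-4,5-dicyclohexyl-1,3,2-dioxaborolane | C/C=C/c1cc([C@@H](C)[C@H](Cl)B2O[C@@H](C3CCCCC3)[C@H](C3CCCCC3)O2)c(OCC=C)c(OC)c1 | intermediate
18 | bromomagnesium borate from 17 and 15 (boron carries the (1R,2R)-1-chloro-2-arylpropyl group, the trimethoxyphenyl group and the diol) | [Mg+2].[Br-].C/C=C/c1cc([C@@H](C)[C@H](Cl)[B-]2(c3cc(OC)c(OC)c(OC)c3)O[C@@H](C3CCCCC3)[C@H](C3CCCCC3)O2)c(OCC=C)c(OC)c1 | intermediate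
19 | (4S,5S)-4,5-dicyclohexyl-2-[(1S,2S)-2-{3-methoxy-5-[(E)-prop-1-enyl]-2-(prop-2-enyloxy)phenyl}-1-(3,4,5-trimethoxyphenyl)propyl]-1,3,2-dioxaborolane | C/C=C/c1cc([C@@H](C)[C@@H](c2cc(OC)c(OC)c(OC)c2)B2O[C@@H](C3CCCCC3)[C@H](C3CCCCC3)O2)c(OCC=C)c(OC)c1 | intermediate
20 | (1S,2R)-2-{3-methoxy-5-[(E)-prop-1-enyl]-2-(prop-2-enyloxy)phenyl}-1-(3,4,5-trimethoxyphenyl)propan-1-ol | C/C=C/c1cc([C@@H](C)[C@@H](c2cc(OC)c(OC)c(OC)c2)O)c(OCC=C)c(OC)c1 | intermediate
21 | 2-[(1S,2R)-1-hydroxy-1-(3,4,5-trimethoxyphenyl)propan-2-yl]-6-methoxy-4-[(E)-prop-1-enyl]phenol | C/C=C/c1cc([C@@H](C)[C@@H](c2cc(OC)c(OC)c(OC)c2)O)c(O)c(OC)c1 | intermediate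
22 | (2R,3R)-7-methoxy-3-methyl-5-[(E)-prop-1-enyl]-2-(3,4,5-trimethoxyphenyl)-2,3-dihydro-1-benzofuran | C/C=C/c1cc(OC)c2c(c1)[C@@H](C)[C@H](c1cc(OC)c(OC)c(OC)c1)O2 | target

## Step count and risks

Total step count: 10 (steps 1 to 10). Longest linear sequence: 8 steps (steps 1, 2, 3, 5, 7, 8, 9 and 10, from 5-bromovanillin). Steps 4 and 6 prepare the carbenoid and the Grignard reagent in side branches, step 4 being run once before step 5 and once before step 7.

Steps most likely to fail:

1. Step 7. The aryl Grignard reagent may add slowly to the hindered boron of 17, or chloride exchange at C2 may occur before the aryl shift, so that the C2 configuration is eroded. The fallback sets out from 13 and comes back to the route at 20. The insertion half of step 7 is run alone and chloro boronic ester 17 is isolated and oxidised with H2O2 in NaHCO3-buffered THF/water, which should give the aldehyde (2R)-2-Ar-propanal F1 with loss of the C2 chlorine. Addition of Grignard reagent 15 at −78 °C, under 1,2-asymmetric induction by the α-aryl centre (attack anti to the aryl group, past the hydrogen), should favour alcohol 20; its C1 epimer, (1R,2R)-2-Ar-1-(3,4,5-trimethoxyphenyl)propan-1-ol F2, is removed by chromatography. C2 is then set by substrate control at a carbonyl group instead of by a 1,2-shift on boron, and the aldehyde is used at once because its α-aryl centre can epimerise.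

2. Step 5. The benzylic chloride 11 may epimerise by chloride exchange, or the ortho-alkoxy aryl group may shift slowly so that oxygen migration (ring expansion of the boronic ester) competes. The fallback sets out from 7 and comes back at 13 by lithiation–borylation with a chiral carbenoid. Ethyl 2,4,6-triisopropylbenzoate is deprotonated with s-BuLi and (−)-sparteine in Et2O at −78 °C to (1S)-1-lithioethyl 2,4,6-triisopropylbenzoate F3, which adds to boron of 7 with retention to give the lithium borate of 7 carrying the (1S)-1-(2,4,6-triisopropylbenzoyloxy)ethyl group F4. On warming (with MgBr2 in methanol if the shift is slow), the aryl group shifts to carbon with inversion and expels the benzoate, which should give 13 directly. C3 is then set by the sparteine-controlled carbenoid and not by the diol.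

3. Step 10. The activated, electron-rich benzylic alcohol may ionise so that C2 is not inverted cleanly, or the hindered secondary alcohol may be activated slowly. The fallback sets out from 21 and comes back at 22 by acid-catalysed dehydrative closure (camphorsulfonic acid, cat., CH2Cl2, 0 °C) through the 3,4,5-trimethoxybenzylic cation. The phenol should capture this cation anti to the C3 methyl group and give the more stable trans ring whatever the configuration of the leaving group. Brief exposure to a weak acid is chosen to spare the propenyl group and the C3 hydrogen. This fallback makes no compound outside the route (none F0).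

## Further compounds

F1 | step 7 | (2R)-2-{3-methoxy-5-[(E)-prop-1-enyl]-2-(prop-2-enyloxy)phenyl}propanal | C/C=C/c1cc([C@@H](C)C=O)c(OCC=C)c(OC)c1
F2 | step 7 | (1R,2R)-2-{3-methoxy-5-[(E)-prop-1-enyl]-2-(prop-2-enyloxy)phenyl}-1-(3,4,5-trimethoxyphenyl)propan-1-ol | C/C=C/c1cc([C@@H](C)[C@H](c2cc(OC)c(OC)c(OC)c2)O)c(OCC=C)c(OC)c1
F3 | step 5 | (1S)-1-lithioethyl 2,4,6-triisopropylbenzoate | C[C@H]([Li])OC(=O)c1c(C(C)C)cc(C(C)C)cc1C(C)C
F4 | step 5 | lithium borate from F3 and 7 (boron carries Ar, the (1S)-1-(2,4,6-triisopropylbenzoyloxy)ethyl group and the diol) | [Li+].C[C@H]([B-]1(c2cc(/C=C/C)cc(OC)c2OCC=C)O[C@@H](C2CCCCC2)[C@H](C2CCCCC2)O1)OC(=O)c1c(C(C)C)cc(C(C)C)cc1C(C)C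
F0 | step 10 | none | none
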